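## Structural features

The target is built on ring A, a cyclohex-2-enone numbered C1 (ketone), C2 (enamide nitrogen), C3 (alkene CH), C4 (tertiary carbinol) and C5–C6 (cis-oxirane, C6 next to the ketone). C2 carries the amide of (2E,4R)-2,4-dimethyloct-2-enoic acid (primed locants). C4 carries an all-E trienamide chain C7–C13 whose nitrogen belongs to ring B, a 2-amino-3-hydroxycyclopent-2-enone (a vinylogous acid). C4 (S), C5 (R) and C6 (S) are contiguous, with the C4 hydroxyl and the oxirane oxygen on the same face of ring A. The fourth stereocentre, C4' (R), is remote and cannot be relayed from the ring. Fragile groups are the α,β-epoxy ketone (bases, nucleophiles, hydrides), the doubly allylic tertiary carbinol, the triene (light, acid), the enamide and the acidic enol of ring B. The real difficulty is to set the absolute and relative configuration of the oxygenated half of ring A on a skeleton that starts without any stereocentre, and to join three sensitive parts late without strong acid or free strong base. The key step exploits that C4 is a fully substituted carbinol carbon para to the C1 carbonyl and bears exactly one exocyclic carbon, C7, at the acid oxidation level. That pattern is what a benzilic shift leaves when the 1,2-dione of a seven-membered ring made of C1–C7 contracts to a six-membered para-quinol.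

## Logic of the disconnections

33 is traced to 32 by cutting only the O–Si bond on the C4 oxygen. The free tertiary carbinol next to a C7 carbonyl would invite an α-ketol shift and would consume base and hydride, so it stays masked until the end. Nothing is gained in skeleton, but every later step becomes compatible. The demand is a final desilylation that spares the oxirane, the triene and the enol of ring B.

32 is cut at the C7=C8 double bond into 22 and 31. C7 is the carbon that the ring contraction delivers as a carbonyl, so an olefination there is the natural use of it. Ring B and six chain carbons then arrive in one piece. The forward step must form an E alkene from a polyanionic phosphonate in the presence of an epoxy ketone, with no free strong base left over.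

31 is cut at the C13–N amide bond into 29 (activated as 30) and 25. 29 goes back through 28 and 27 to 26 by cutting the C8–P and then the C8–Br bond, which keeps the E,E-diene of 26 untouched. 25 is cut at its C–N bond to 24 and then to 23. The demand is N- over O-acylation of the enolised amino dione and terminal selectivity in the allylic bromination.

22 is traced through 21 to 20 by changes of oxidation level only, at C7 (ester to aldehyde) and at C1 (ketone to carbinol and back). No bond of the skeleton is cut. The forward steps must accept that hydride reaches the ketone before the ester and must correct this by re-oxidation.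

20 is cut at the C2–N bond into 10 and 19. Keeping nitrogen out of ring A until after the contraction and the epoxidation leaves those steps with a symmetric, nitrogen-free substrate. The gain is a fully convergent acyl chain. The demand is a C–N coupling at an α-iodoenone that tolerates the epoxy ketone.

19 is traced to 18 (amide C–N), and 18 is cut at C2'=C3' into 17 and 16. 17 comes from 15, 15 from 14 by cutting the acyl–N bond to the auxiliary, 14 from 13 by cutting the C4'–CH3 bond, and 13 from 11 and 12. The single remote stereocentre is thus set by a reliable auxiliary alkylation. The demand is an E-selective olefination of an epimerisable α-branched aldehyde.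

10 is traced to 9 (O–Si) and 9 to 8 (C2–I). Only C2=C3 is an enone alkene, so the halogen can go to one position only.

8 is cut at the two oxirane C–O bonds to give 7. This removes all three ring stereocentres at once and leads to an achiral, mirror-symmetric dienone. The forward step must choose one of two enantiotopic enone arms and the face syn to the C4 oxygen.

7 is cut at the C4–C5 ring bond while C5 is reconnected to C7, which leads to the seven-membered 4 and to 5. The quaternary carbinol, its one-carbon substituent and the para relationship to C1 all come from one rearrangement of a symmetric trione. The demand is carbonyl addition at the vicinal dione in preference to conjugate addition or electron transfer.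

4 goes back to 3 by removal of two hydroxyl hydrogens, and 3 to 1 (via 2) by cutting the C–O bond on the ring carbon para to the oxygenated pair. This ends in a cheap seven-membered starting material.

## Other disconnections considered

Alternative 1: The cut assigns the C4–O bond and both C–O bonds of the C5–C6 oxirane (plus a temporary C3–O bond) to one molecule of oxygen. The substrate is the diene A2, a cyclohexa-3,5-diene with a tert-butyldimethylsilyloxy group on C1 and a (triisopropylsilyl)ethynyl group on C4. In the forward step, sensitised photo-oxygenation adds oxygen across C3 and C6 on the face away from the silyloxy group, and a cobalt porphyrin isomerises the endoperoxide in the same flask to the syn bis-epoxide A1.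
- In its favour: both oxygens arrive on one face by the nature of the cycloaddition and rearrangement, so the syn relation of the C4 oxygen and the oxirane is a mechanistic certainty, and the absolute configuration follows from the one stereocentre of A2. On this point the alternative is better than the chosen plan, where both rest on reagent control in step 4.
- Against it here: A2 is one elimination away from an arene and must be made enantiopure. Its C1 stereocentre is later destroyed by oxidation. The C3–C4 oxirane of A1 must be opened by β-elimination to unveil C2=C3 and the C4 hydroxyl. The alkyne must become the E C7=C8 alkene by hydrometalation next to a tertiary carbinol. C2 still has no nitrogen.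
- Comparison: on structure, A1 holds C7 and C8 but at the wrong oxidation level for olefination, whereas 7 has C7 as a carbonyl. On mechanism, the alternative is pericyclic and substrate-controlled and so more predictable than the contraction of step 3. On the C2–N bond the two plans are equal. On step economy the alternative needs more operations both before and after its key step, so the chosen plan should be shorter.

Alternative 2: The cut traces the C1–O and C6–O bonds to a cis-dihydroxylation of bromobenzene A4. In the forward step, whole cells expressing the arene dioxygenase convert A4 into the cis-dihydrodiol A3, with bromine on the carbon that becomes C2.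
- In its favour: A3 is expected as essentially one enantiomer and is obtainable in quantity, and the halogen for the C2–N coupling is already in place, which would save step 5. On both points the alternative is better than the chosen plan.
- Against it here: A3 has no carbon on C4 and no oxygen on C4 or C5. The tertiary carbinol would need oxidation of C4 to a ketone and a face-selective addition of a C7 nucleophile. The oxirane would need functionalisation of C5 and closure with inversion. C1 must be oxidised. All of this happens on a diene that dimerises and aromatises easily, with several protecting-group changes.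
- Comparison: on structure, A3 maps C1, C2 and C6, while the chosen key step maps C4 and C7, the atoms hardest to add later. On mechanism, the enzymatic step is fully precedented and the contraction is not, so the alternative carries less risk at its key step. On step economy, it has no steps before the key step but clearly more after it. Overall the chosen plan should be shorter, while the alternative is the safer source of absolute configuration.

Alternative 3: The cut is the pair of oxirane C–O bonds, as in step 4 of the chosen plan, but on the achiral para-quinol A6, which carries a (triisopropylsilyl)ethynyl group on C4. The forward step is the alkoxide-directed, tartrate-controlled nucleophilic epoxidation with a trityl-type hydroperoxide and gives the syn-epoxyquinol A5.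
- In its favour: A6 should be reachable in two conventional steps from a protected quinone and a metal acetylide, so the quinol rests on known chemistry. That is better than the chosen plan, whose quinol 7 depends on an untested rearrangement. The alkyne is inert to the peroxide anion, whereas the ester of 7 is a possible second electrophile.
- Equal point: the desymmetrisation itself is the same operation in both plans.
- Against it here: the alkyne must be turned into the E C7=C8 bond by desilylation and hydrometalation of a hindered propargylic tertiary carbinol and then joined to a dienyl halide by cross-coupling. These are further metal-mediated steps on the epoxy ketone. 7 delivers C7 as a carbonyl for one convergent olefination with the complete dienamide 31.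
- Comparison: on structure, both quinols hold the same ring; A5 has C7 and C8, 8 has C7 only. On mechanism, the plans are equal at the epoxidation and the alternative is safer before it. On step economy, the alternative reaches its epoxyquinol in fewer steps than 8 is reached from 1, and the endgames are of similar length. The chosen plan is kept for the carbonyl handle at C7 and for the short access to a C4-carboxylated para-quinol that the contraction would open.

Key step: step 3

Assumption: the sense of induction of the tartrate in step 4 cannot be predicted with confidence for a tertiary quinol alkoxide. Whichever enantiomer of diisopropyl tartrate gives oxirane 8 is meant.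

Remark: the structures of 4 and 7 are consistent with the contraction (C7H4O3 + CH4O = C8H8O4), and no correction is needed. The precursor is improved only in its handling: 4 is converted into its methanol hemiketal 6 before any base is added.

## Route

Step 1
Reactants: 1 tropolone
Product: 3 5-hydroxytropolone, via potassium tropolon-5-yl sulfate 2 (not isolated)
Conditions: K2S2O8, aq. KOH, 0 °C → rt; then conc. HCl, 90 °C
Reagents that add atoms: potassium peroxodisulfate, [K+].[K+].[O-]S(=O)(=O)OOS([O-])(=O)=O (source of the C5 oxygen)
Why: Elbs persulfate oxidation: the tropolonate attacks a peroxide oxygen through the ring carbon para to the oxygenated pair, and acid hydrolyses the aryl sulfate 2; this is the established entry to 5-hydroxytropolone.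

Step 2
Reactants: 3 5-hydroxytropolone
Product: 4 para-tropoquinone (cyclohepta-3,6-diene-1,2,5-trione)
Conditions: DDQ, dry 1,4-dioxane, rt, dark; filter; evaporate cold; use at once
Reagents that add atoms: none
Why: Quinone-type dehydrogenation of the vinylogous hydroquinone 3 by a high-potential quinone; the reduced oxidant is filtered off and moisture is excluded because 4 hydrates readily.

Step 3
Reactants: 4 para-tropoquinone; 5 methanol
Product: 7 methyl 1-hydroxy-4-oxocyclohexa-2,5-diene-1-carboxylate, via hemiketal 2-hydroxy-2-methoxycyclohepta-3,6-diene-1,5-dione 6 (not isolated)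
Conditions: MeOH/THF, −40 °C, 15 min; then NaOMe (0.15 equiv), −40 → −15 °C; AcOH quench
Reagents that add atoms: none
Why: Proposed new method: a benzilic ester rearrangement has not been shown on a tropoquinone, the closest known reaction types being the alkoxide-induced benzilic ester contraction of non-enolisable cyclic 1,2-diones and the base-induced contraction of tropolone derivatives to benzoates. Methanol first adds reversibly to one of the two equivalent, mutually activated dione carbonyls to give hemiketal 6, so that carbonyl addition is settled before any base is present. Catalytic methoxide then deprotonates 6, and the alkoxide pushes the vinylic ring carbon C5 in a 1,2-shift onto the neighbouring carbonyl carbon C4; this forms the C4–C5 bond, turns the attacked carbon into the exocyclic ester carbon C7 and leaves C4 as a tertiary alkoxide that methanol protonates, regenerating methoxide. The six-membered ring is closed by this 1,2-shift, a seven-to-six ring contraction, and not by cyclisation of a chain. No stereocentre is formed: the mirror plane of 4 through the isolated carbonyl makes both dione carbonyls and both migrating carbons equivalent, and 7 is achiral. The step needs chemoselectivity for carbonyl addition over conjugate addition to the ene-dione and over electron transfer; hemiketal pre-formation, low temperature and a substoichiometric hard alkoxide should secure it. Ester resonance and relief of the strained, dipole-opposed trione drive the shift, the ester blocks the decarboxylative aromatisation open to a free acid, and the early acetic acid quench limits methoxide attack on the product.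

Step 4
Reactants: 7 methyl 1-hydroxy-4-oxocyclohexa-2,5-diene-1-carboxylate
Product: 8 methyl (1R,2S,6S)-2-hydroxy-5-oxo-7-oxabicyclo[4.1.0]hept-3-ene-2-carboxylate
Conditions: Ph3COOH, NaN(SiMe3)2, diisopropyl tartrate of the enantiomeric series that gives 8, 4 Å MS, PhMe, −55 °C; AcOH quench
Reagents that add atoms: trityl hydroperoxide, OOC(c1ccccc1)(c1ccccc1)c1ccccc1
Why: Tartrate-mediated, alkoxide-directed nucleophilic (Weitz–Scheffer) epoxidation, a reaction type established for hydroxyl-bearing cyclohexadienones. The sodium alkoxide on C4 holds the tritylperoxide on its own face, so the oxirane forms syn to the C4 oxygen; the tartrate in the sodium aggregate selects one of the two enantiotopic enone arms and so sets C4, C5 and C6 together.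

Step 5
Reactants: 8 methyl (1R,2S,6S)-2-hydroxy-5-oxo-7-oxabicyclo[4.1.0]hept-3-ene-2-carboxylate
Product: 9 methyl (1R,2S,6S)-2-hydroxy-4-iodo-5-oxo-7-oxabicyclo[4.1.0]hept-3-ene-2-carboxylate
Conditions: I2, pyridine, DMAP (cat.), CH2Cl2, 0 °C → rt, dark
Reagents that add atoms: iodine, II
Why: α-Iodination of an enone by amine conjugate addition, iodination of the enolate and elimination (Baylis–Hillman-type sequence); C2=C3 is the only enone alkene, and no stereocentre is touched.

Step 6
Reactants: 9 methyl (1R,2S,6S)-2-hydroxy-4-iodo-5-oxo-7-oxabicyclo[4.1.0]hept-3-ene-2-carboxylate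
Product: 10 methyl (1R,2S,6S)-4-iodo-5-oxo-2-(triethylsilyloxy)-7-oxabicyclo[4.1.0]hept-3-ene-2-carboxylate
Conditions: Et3SiOTf, 2,6-lutidine, CH2Cl2, −78 → 0 °C
Reagents that add atoms: triethylsilyl trifluoromethanesulfonate, CC[Si](CC)(CC)OS(=O)(=O)C(F)(F)F
Why: Silylation of a hindered tertiary alcohol with a silyl triflate; the ether prevents the α-ketol shift and alkoxide-triggered fragmentation in the basic and reducing steps that follow.

Step 7
Reactants: 11 (R)-4-benzyl-1,3-oxazolidin-2-one; 12 hexanoyl chloride
Product: 13 (R)-4-benzyl-3-hexanoyl-1,3-oxazolidin-2-one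
Conditions: n-BuLi, THF, −78 °C; then 12, −78 → 0 °C
Reagents that add atoms: none
Why: N-Acylation of the lithiated oxazolidinone by the acid chloride, the standard loading of an Evans auxiliary.

Step 8
Reactants: 13 (R)-4-benzyl-3-hexanoyl-1,3-oxazolidin-2-one
Product: 14 (R)-4-benzyl-3-[(2R)-2-methylhexanoyl]-1,3-oxazolidin-2-one
Conditions: NaN(SiMe3)2, THF, −78 °C; MeI, −78 → −40 °C
Reagents that add atoms: iodomethane, CI
Why: Evans asymmetric alkylation: the chelated Z-enolate is methylated on the face away from the benzyl group, which with the (R)-auxiliary gives the (2R)-2-methylhexanoyl unit, the future C4'.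

Step 9
Reactants: 14 (R)-4-benzyl-3-[(2R)-2-methylhexanoyl]-1,3-oxazolidin-2-one
Product: 15 (2R)-2-methylhexan-1-ol
Conditions: LiBH4, MeOH (1 equiv), Et2O, 0 °C
Reagents that add atoms: none
Why: Reductive cleavage of the exocyclic imide carbonyl by borohydride; the stereocentre is not epimerised because the carbonyl next to it is removed, and the auxiliary is recovered.

Step 10
Reactants: 15 (2R)-2-methylhexan-1-ol; 16 ethyl 2-(triphenylphosphoranylidene)propanoate
Product: 18 ethyl (2E,4R)-2,4-dimethyloct-2-enoate, via (2R)-2-methylhexanal 17 (not isolated)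
Conditions: PhI(OAc)2, TEMPO (cat.), CH2Cl2, rt; then 16, rt → 40 °C
Reagents that add atoms: none
Why: Nitroxyl-catalysed oxidation to the aldehyde, which is trapped in the same flask by the stabilised ylide (Wittig reaction) before it can epimerise or evaporate; stabilised α-methyl ylides give the E trisubstituted enoate.

Step 11
Reactants: 18 ethyl (2E,4R)-2,4-dimethyloct-2-enoate
Product: 19 (2E,4R)-2,4-dimethyloct-2-enamide
Conditions: AlMe3, NH4Cl, PhMe, 0 °C → rt; then 18, 50 °C; aq. HCl work-up
Reagents that add atoms: ammonium chloride, [NH4+].[Cl-]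
Why: Weinreb-type aminolysis of an ester by the aluminium amide made from AlMe3 and NH4Cl; the α- and β-substituents disfavour conjugate addition, and the allylic stereocentre is not acidic under these conditions.

Step 12
Reactants: 10 methyl (1R,2S,6S)-4-iodo-5-oxo-2-(triethylsilyloxy)-7-oxabicyclo[4.1.0]hept-3-ene-2-carboxylate; 19 (2E,4R)-2,4-dimethyloct-2-enamide
Product: 20 methyl (1R,2S,6S)-4-{[(2E,4R)-2,4-dimethyloct-2-enoyl]amino}-5-oxo-2-(triethylsilyloxy)-7-oxabicyclo[4.1.0]hept-3-ene-2-carboxylate
Conditions: CuI (cat.), MeNHCH2CH2NHMe, K2CO3, PhMe, 60 °C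
Reagents that add atoms: none
Why: Goldberg-type CuI/diamine-catalysed amidation of a vinyl iodide with a primary amide, a reaction type established for vinyl iodides including 2-iodoenones, with the alkene position retained; the silyl ether and the heterogeneous carbonate should keep the epoxy ketone intact.

Step 13
Reactants: 20 methyl (1R,2S,6S)-4-{[(2E,4R)-2,4-dimethyloct-2-enoyl]amino}-5-oxo-2-(triethylsilyloxy)-7-oxabicyclo[4.1.0]hept-3-ene-2-carboxylate
Product: 21 (2E,4R)-N-[(1R,2RS,5S,6R)-5-formyl-2-hydroxy-5-(triethylsilyloxy)-7-oxabicyclo[4.1.0]hept-3-en-3-yl]-2,4-dimethyloct-2-enamide (both epimers at the C1 carbinol of ring A)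
Conditions: i-Bu2AlH (3.5 equiv), CH2Cl2, −78 °C; MeOH, then aq. KNaC4H4O6 (potassium sodium tartrate)
Reagents that add atoms: none
Why: Partial ester reduction: the first equivalent deprotonates the amide, the second reduces the C1 ketone (hydride anti to the oxirane), and the third turns the α-silyloxy ester into a chelated tetrahedral aluminate that survives at −78 °C and gives the aldehyde on work-up. The configuration at C1 is of no consequence because step 14 removes it.

Step 14
Reactants: 21 (2E,4R)-N-[(1R,2RS,5S,6R)-5-formyl-2-hydroxy-5-(triethylsilyloxy)-7-oxabicyclo[4.1.0]hept-3-en-3-yl]-2,4-dimethyloct-2-enamide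
Product: 22 (2E,4R)-N-[(1S,5S,6R)-5-formyl-2-oxo-5-(triethylsilyloxy)-7-oxabicyclo[4.1.0]hept-3-en-3-yl]-2,4-dimethyloct-2-enamide
Conditions: Dess–Martin periodinane, NaHCO3, CH2Cl2, 0 °C → rt
Reagents that add atoms: none
Why: Dess–Martin oxidation returns the C1 carbinol to the enone without touching the non-enolisable aldehyde; any over-reduced primary alcohol carried from step 13 converges on the same aldehyde.

Step 15
Reactants: 23 cyclopentane-1,3-dione
Product: 24 2-(hydroxyimino)cyclopentane-1,3-dione
Conditions: NaNO2, aq. HCl, 0–5 °C
Reagents that add atoms: sodium nitrite, [Na+].[O-]N=O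
Why: C-Nitrosation of the enolised 1,3-dione at C2 and tautomerisation to the oxime, the classical nitrosation of an active methylene.

Step 16
Reactants: 24 2-(hydroxyimino)cyclopentane-1,3-dione
Product: 25 2-amino-3-hydroxycyclopent-2-en-1-one hydrochloride
Conditions: H2 (3 bar), Pd/C, HCl (1.1 equiv), MeOH, rt
Reagents that add atoms: hydrogen chloride, Cl
Why: Catalytic hydrogenation of an α-oximino 1,3-dione to the amine, trapped as its hydrochloride so that the α-amino dione cannot self-condense.

Step 17
Reactants: 26 ethyl sorbate
Product: 27 ethyl (2E,4E)-6-bromohexa-2,4-dienoate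
Conditions: NBS, AIBN (cat.), PhCF3, 85 °C
Reagents that add atoms: N-bromosuccinimide, O=C1CCC(=O)N1Br
Why: Wohl–Ziegler bromination: hydrogen abstraction from the terminal methyl gives a delocalised radical that is brominated at the terminus, which keeps the conjugated E,E-dienoate.

Step 18
Reactants: 27 ethyl (2E,4E)-6-bromohexa-2,4-dienoate
Product: 28 ethyl (2E,4E)-6-(diethoxyphosphoryl)hexa-2,4-dienoate
Conditions: P(OEt)3, neat, 120 °C
Reagents that add atoms: triethyl phosphite, CCOP(OCC)OCC
Why: Michaelis–Arbuzov reaction of a primary allylic bromide.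

Step 19
Reactants: 28 ethyl (2E,4E)-6-(diethoxyphosphoryl)hexa-2,4-dienoate
Product: 29 (2E,4E)-6-(diethoxyphosphoryl)hexa-2,4-dienoic acid
Conditions: LiOH, THF/H2O, 0 °C → rt; then 1 M HCl to pH 2
Reagents that add atoms: lithium hydroxide, [Li+].[OH-] (source of the new carboxyl oxygen)
Why: Saponification of the carboxylic ester, which is much faster than attack on the phosphonate diester.

Step 20
Reactants: 29 (2E,4E)-6-(diethoxyphosphoryl)hexa-2,4-dienoic acid; 25 2-amino-3-hydroxycyclopent-2-en-1-one hydrochloride
Product: 31 diethyl [(2E,4E)-6-[(2-hydroxy-5-oxocyclopent-1-en-1-yl)amino]-6-oxohexa-2,4-dien-1-yl]phosphonate, via (2E,4E)-6-(diethoxyphosphoryl)hexa-2,4-dienoyl chloride 30 (not isolated)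
Conditions: (COCl)2, DMF (cat.), CH2Cl2, 0 °C → rt; evaporate; then 25, Et3N, CH2Cl2/DMF, 0 °C → rt
Reagents that add atoms: oxalyl chloride, O=C(Cl)C(=O)Cl (its chlorine is held by 30 only)
Why: Acid chloride formation and N-acylation of the amine; nitrogen is the more nucleophilic site, and any enol ester that forms passes its acyl group on to nitrogen.

Step 21
Reactants: 22 (2E,4R)-N-[(1S,5S,6R)-5-formyl-2-oxo-5-(triethylsilyloxy)-7-oxabicyclo[4.1.0]hept-3-en-3-yl]-2,4-dimethyloct-2-enamide; 31 diethyl [(2E,4E)-6-[(2-hydroxy-5-oxocyclopent-1-en-1-yl)amino]-6-oxohexa-2,4-dien-1-yl]phosphonate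
Product: 32 (2E,4R)-N-[(1S,5S,6R)-5-[(1E,3E,5E)-7-[(2-hydroxy-5-oxocyclopent-1-en-1-yl)amino]-7-oxohepta-1,3,5-trien-1-yl]-2-oxo-5-(triethylsilyloxy)-7-oxabicyclo[4.1.0]hept-3-en-3-yl]-2,4-dimethyloct-2-enamide
Conditions: 31 (2.2 equiv), LiN(SiMe3)2 (6.4 equiv), THF/DMPU, −78 °C; then 22, −78 → −20 °C; AcOH quench
Reagents that add atoms: none
Why: Vinylogous Horner–Wadsworth–Emmons olefination: the enol and amide of ring B are deprotonated first, and the third equivalent of base gives the phosphonate carbanion, which attacks the aldehyde through the carbon next to phosphorus. Reversible addition and syn-elimination of phosphate give the E C7=C8 bond, the E,E-diene is unchanged, and the aldehyde is far more electrophilic than the C1 ketone, whose neighbouring amide is present as its anion.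

Step 22
Reactants: 32 (2E,4R)-N-[(1S,5S,6R)-5-[(1E,3E,5E)-7-[(2-hydroxy-5-oxocyclopent-1-en-1-yl)amino]-7-oxohepta-1,3,5-trien-1-yl]-2-oxo-5-(triethylsilyloxy)-7-oxabicyclo[4.1.0]hept-3-en-3-yl]-2,4-dimethyloct-2-enamide
Product: 33 (2E,4R)-N-[(1S,5S,6R)-5-hydroxy-5-[(1E,3E,5E)-7-[(2-hydroxy-5-oxocyclopent-1-en-1-yl)amino]-7-oxohepta-1,3,5-trien-1-yl]-2-oxo-7-oxabicyclo[4.1.0]hept-3-en-3-yl]-2,4-dimethyloct-2-enamide (the target)
Conditions: HF·pyridine, pyridine, THF, 0 °C → rt
Reagents that add atoms: none
Why: Fluoride-driven cleavage of the triethylsilyl ether under buffered, weakly acidic conditions that the epoxy ketone, the triene and the enol of ring B should tolerate.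

## Compound list

1 | tropolone (2-hydroxycyclohepta-2,4,6-trien-1-one) | O=C1C=CC=CC=C1O | starting material
2 | potassium tropolon-5-yl sulfate (potassium 4-hydroxy-5-oxocyclohepta-1,3,6-trien-1-yl sulfate) | O=C1C=CC(OS(=O)(=O)[O-])=CC=C1O.[K+] | intermediate
3 | 5-hydroxytropolone (2,5-dihydroxycyclohepta-2,4,6-trien-1-one) | O=C1C=CC(O)=CC=C1O | intermediate
4 | para-tropoquinone (cyclohepta-3,6-diene-1,2,5-trione) | O=C1C=CC(=O)C(=O)C=C1 | intermediate
5 | methanol | CO | starting material
6 | 2-hydroxy-2-methoxycyclohepta-3,6-diene-1,5-dione (methanol hemiketal of 4) | COC1(O)C=CC(=O)C=CC1=O | intermediate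
7 | methyl 1-hydroxy-4-oxocyclohexa-2,5-diene-1-carboxylate | COC(=O)C1(O)C=CC(=O)C=C1 | intermediate
8 | methyl (1R,2S,6S)-2-hydroxy-5-oxo-7-oxabicyclo[4.1.0]hept-3-ene-2-carboxylate | C1=C[C@@](O)(C(=O)OC)[C@@H]2O[C@@H]2C1=O | intermediate
9 | methyl (1R,2S,6S)-2-hydroxy-4-iodo-5-oxo-7-oxabicyclo[4.1.0]hept-3-ene-2-carboxylate | IC1=C[C@@](O)(C(=O)OC)[C@@H]2O[C@@H]2C1=O | intermediate
10 | methyl (1R,2S,6S)-4-iodo-5-oxo-2-(triethylsilyloxy)-7-oxabicyclo[4.1.0]hept-3-ene-2-carboxylate | IC1=C[C@@](O[Si](CC)(CC)CC)(C(=O)OC)[C@@H]2O[C@@H]2C1=O | intermediate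
11 | (R)-4-benzyl-1,3-oxazolidin-2-one | O=C1N[C@H](Cc2ccccc2)CO1 | starting material
12 | hexanoyl chloride | CCCCCC(Cl)=O | starting material
13 | (R)-4-benzyl-3-hexanoyl-1,3-oxazolidin-2-one | CCCCCC(=O)N1[C@H](Cc2ccccc2)COC1=O | intermediate
14 | (R)-4-benzyl-3-[(2R)-2-methylhexanoyl]-1,3-oxazolidin-2-one | CCCC[C@@H](C)C(=O)N1[C@H](Cc2ccccc2)COC1=O | intermediate
15 | (2R)-2-methylhexan-1-ol | CCCC[C@@H](C)CO | intermediate
16 | ethyl 2-(triphenylphosphoranylidene)propanoate | CCOC(=O)C(C)=P(c1ccccc1)(c1ccccc1)c1ccccc1 | starting material
17 | (2R)-2-methylhexanal | CCCC[C@@H](C)C=O | intermediate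
18 | ethyl (2E,4R)-2,4-dimethyloct-2-enoate | CCCC[C@@H](C)/C=C(\C)C(=O)OCC | intermediate
19 | (2E,4R)-2,4-dimethyloct-2-enamide | CCCC[C@@H](C)/C=C(\C)C(N)=O | intermediate
20 | methyl (1R,2S,6S)-4-{[(2E,4R)-2,4-dimethyloct-2-enoyl]amino}-5-oxo-2-(triethylsilyloxy)-7-oxabicyclo[4.1.0]hept-3-ene-2-carboxylate | CCCC[C@@H](C)/C=C(\C)C(=O)NC1=C[C@@](O[Si](CC)(CC)CC)(C(=O)OC)[C@@H]2O[C@@H]2C1=O | intermediate
21 | (2E,4R)-N-[(1R,2RS,5S,6R)-5-formyl-2-hydroxy-5-(triethylsilyloxy)-7-oxabicyclo[4.1.0]hept-3-en-3-yl]-2,4-dimethyloct-2-enamide (carbinol epimers) | CCCC[C@@H](C)/C=C(\C)C(=O)NC1=C[C@@](O[Si](CC)(CC)CC)(C=O)[C@@H]2O[C@@H]2C1O | intermediate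
22 | (2E,4R)-N-[(1S,5S,6R)-5-formyl-2-oxo-5-(triethylsilyloxy)-7-oxabicyclo[4.1.0]hept-3-en-3-yl]-2,4-dimethyloct-2-enamide | CCCC[C@@H](C)/C=C(\C)C(=O)NC1=C[C@@](O[Si](CC)(CC)CC)(C=O)[C@@H]2O[C@@H]2C1=O | intermediate
23 | cyclopentane-1,3-dione | O=C1CCC(=O)C1 | starting material
24 | 2-(hydroxyimino)cyclopentane-1,3-dione | O=C1CCC(=O)C1=NO | intermediate
25 | 2-amino-3-hydroxycyclopent-2-en-1-one hydrochloride | Cl.NC1=C(O)CCC1=O | intermediate
26 | ethyl sorbate (ethyl (2E,4E)-hexa-2,4-dienoate) | CCOC(=O)/C=C/C=C/C | starting material
27 | ethyl (2E,4E)-6-bromohexa-2,4-dienoate | CCOC(=O)/C=C/C=C/CBr | intermediate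
28 | ethyl (2E,4E)-6-(diethoxyphosphoryl)hexa-2,4-dienoate | CCOC(=O)/C=C/C=C/CP(=O)(OCC)OCC | intermediate
29 | (2E,4E)-6-(diethoxyphosphoryl)hexa-2,4-dienoic acid | OC(=O)/C=C/C=C/CP(=O)(OCC)OCC | intermediate
30 | (2E,4E)-6-(diethoxyphosphoryl)hexa-2,4-dienoyl chloride | O=C(Cl)/C=C/C=C/CP(=O)(OCC)OCC | intermediate
31 | diethyl [(2E,4E)-6-[(2-hydroxy-5-oxocyclopent-1-en-1-yl)amino]-6-oxohexa-2,4-dien-1-yl]phosphonate | CCOP(=O)(OCC)C/C=C/C=C/C(=O)NC1=C(O)CCC1=O | intermediate
32 | (2E,4R)-N-[(1S,5S,6R)-5-[(1E,3E,5E)-7-[(2-hydroxy-5-oxocyclopent-1-en-1-yl)amino]-7-oxohepta-1,3,5-trien-1-yl]-2-oxo-5-(triethylsilyloxy)-7-oxabicyclo[4.1.0]hept-3-en-3-yl]-2,4-dimethyloct-2-enamide | CCCC[C@@H](C)/C=C(\C)C(=O)NC1=C[C@@](O[Si](CC)(CC)CC)(/C=C/C=C/C=C/C(=O)NC2=C(O)CCC2=O)[C@@H]2O[C@@H]2C1=O | intermediate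
33 | (2E,4R)-N-[(1S,5S,6R)-5-hydroxy-5-[(1E,3E,5E)-7-[(2-hydroxy-5-oxocyclopent-1-en-1-yl)amino]-7-oxohepta-1,3,5-trien-1-yl]-2-oxo-7-oxabicyclo[4.1.0]hept-3-en-3-yl]-2,4-dimethyloct-2-enamide | CCCC[C@@H](C)/C=C(\C)C(=O)NC1=C[C@@](O)(/C=C/C=C/C=C/C(=O)NC2=C(O)CCC2=O)[C@@H]2O[C@@H]2C1=O | target

## Step count and least certain steps

Total: 22 steps (11 on the core line, 5 for amide 19, 6 for phosphonate 31). Longest linear sequence: 11 steps, from 1 to 33 (steps 1–6, 12–14, 21 and 22).

Step 3 (key step, proposed new method). Most likely to go wrong: methoxide is diverted into conjugate addition at the ene-dione carbons or into electron transfer that reduces the quinone back towards 3, and the product ester is cleaved by methoxide with aromatisation. The reason is that 4 is a strong oxidant and a multiple Michael acceptor, and 7 is one C–C cleavage away from a hydroquinone. The fallback uses known chemistry and leaves the tropolone series, keeping only methanol 5 of the route. 4-Methoxyphenol F1 is oxidised with PhI(OAc)2 in 5 to the quinone monoketal 4,4-dimethoxycyclohexa-2,5-dien-1-one F2. 1-Methoxyvinyllithium (from methyl vinyl ether and t-BuLi, THF, −78 °C) adds to the carbonyl of F2 and gives 4,4-dimethoxy-1-(1-methoxyethenyl)cyclohexa-2,5-dien-1-ol F3. One equivalent of ozone at −78 °C (CH2Cl2/MeOH, pyridine; then Me2S) cleaves the electron-rich enol ether alkene selectively to the ester, methyl 1-hydroxy-4,4-dimethoxycyclohexa-2,5-diene-1-carboxylate F4. Aqueous acetic acid removes the ketal, and the route is rejoined at 7.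

Step 4. Most likely to go wrong: poor discrimination between the enantiotopic enone arms, or loss of syn delivery. The tertiary alkoxide sits directly on the ring and next to an ester that can also bind sodium, so the aggregate differs from those of the primary alkoxides for which the tartrate system is established. Attack of the peroxide anion on the ester is a further risk. The fallback gives up desymmetrisation for resolution. From 7, an achiral alkoxide-directed epoxidation (t-BuOOH, DBU, CH2Cl2, 0 °C) should give the syn epoxide as the racemate of 8 and its mirror image, methyl (1S,2R,6R)-2-hydroxy-5-oxo-7-oxabicyclo[4.1.0]hept-3-ene-2-carboxylate F5. Preparative chromatography on a chiral stationary phase separates them, and the route is rejoined at 8.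

Step 12. Most likely to go wrong: base- or copper-induced opening of the epoxy ketone, reductive loss of iodine, or slow coupling next to the fully substituted C4, because the reaction needs carbonate and heat. The fallback brings nitrogen in as azide and forms the amide by acylation. From 10, CuI-catalysed azidation at room temperature (NaN3, sodium ascorbate NaC6H7O6, MeNHCH2CH2NHMe, EtOH/H2O) would give methyl (1R,2S,6S)-4-azido-5-oxo-2-(triethylsilyloxy)-7-oxabicyclo[4.1.0]hept-3-ene-2-carboxylate F6. Staudinger reduction (PPh3, THF/H2O) gives the amine, methyl (1R,2S,6S)-4-amino-5-oxo-2-(triethylsilyloxy)-7-oxabicyclo[4.1.0]hept-3-ene-2-carboxylate F7. F7 is acylated at once (Et3N, CH2Cl2, 0 °C) with (2E,4R)-2,4-dimethyloct-2-enoyl chloride F9. F9 is made from 18 by saponification with LiOH to (2E,4R)-2,4-dimethyloct-2-enoic acid F8 and treatment with oxalyl chloride. The route is rejoined at 20.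

Step 13. Most likely to go wrong: a spread of oxidation levels at C7, lactol formation from the minor C1 epimer (whose hydroxyl is cis to the formyl group) followed by oxidation to a lactone in step 14, and hydride opening of the oxirane, because three reducible sites compete for one reagent. The fallback moves the redox adjustment ahead of the C–N coupling. From 10, excess i-Bu2AlH (−78 → −40 °C) reduces ketone and ester fully to the diol, (1R,2RS,5R,6R)-5-(hydroxymethyl)-3-iodo-5-(triethylsilyloxy)-7-oxabicyclo[4.1.0]hept-3-en-2-ol F10. MnO2 in CH2Cl2 oxidises only the allylic carbinol and gives (1S,5R,6R)-5-(hydroxymethyl)-3-iodo-5-(triethylsilyloxy)-7-oxabicyclo[4.1.0]hept-3-en-2-one F11. The CuI-catalysed amidation of step 12 with 19 gives (2E,4R)-N-[(1S,5R,6R)-5-(hydroxymethyl)-2-oxo-5-(triethylsilyloxy)-7-oxabicyclo[4.1.0]hept-3-en-3-yl]-2,4-dimethyloct-2-enamide F12. Dess–Martin oxidation of the primary alcohol rejoins the route at 22.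

Step 21. Most likely to go wrong: incomplete formation or poor solubility of the polyanion of 31, proton transfer from the amide of 22 that quenches the carbanion, incomplete E selectivity at C7=C8, and deformylation of the hindered aldehyde by hard base. The fallback separates the olefination from ring B. From 22, the lithium salt of 28 (LiN(SiMe3)2, THF, −78 °C) gives the triene ester, ethyl (2E,4E,6E)-7-[(1R,2S,6S)-4-{[(2E,4R)-2,4-dimethyloct-2-enoyl]amino}-5-oxo-2-(triethylsilyloxy)-7-oxabicyclo[4.1.0]hept-3-en-2-yl]hepta-2,4,6-trienoate F13. Me3SnOH in 1,2-dichloroethane at 70 °C cleaves the ester under near-neutral conditions to the corresponding trienoic acid F14. Coupling of F14 with 25 (EDC·HCl, HOBt, i-Pr2NEt, DMF) rejoins the route at 32.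

## Further compounds

F1 | step 3 | 4-methoxyphenol | COc1ccc(O)cc1
F2 | step 3 | 4,4-dimethoxycyclohexa-2,5-dien-1-one | COC1(OC)C=CC(=O)C=C1
F3 | step 3 | 4,4-dimethoxy-1-(1-methoxyethenyl)cyclohexa-2,5-dien-1-ol | COC(=C)C1(O)C=CC(OC)(OC)C=C1
F4 | step 3 | methyl 1-hydroxy-4,4-dimethoxycyclohexa-2,5-diene-1-carboxylate | COC(=O)C1(O)C=CC(OC)(OC)C=C1
F5 | step 4 | methyl (1S,2R,6R)-2-hydroxy-5-oxo-7-oxabicyclo[4.1.0]hept-3-ene-2-carboxylate | C1=C[C@](O)(C(=O)OC)[C@H]2O[C@H]2C1=O
F6 | step 12 | methyl (1R,2S,6S)-4-azido-5-oxo-2-(triethylsilyloxy)-7-oxabicyclo[4.1.0]hept-3-ene-2-carboxylate | [N-]=[N+]=NC1=C[C@@](O[Si](CC)(CC)CC)(C(=O)OC)[C@@H]2O[C@@H]2C1=O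
F7 | step 12 | methyl (1R,2S,6S)-4-amino-5-oxo-2-(triethylsilyloxy)-7-oxabicyclo[4.1.0]hept-3-ene-2-carboxylate | NC1=C[C@@](O[Si](CC)(CC)CC)(C(=O)OC)[C@@H]2O[C@@H]2C1=O
F8 | step 12 | (2E,4R)-2,4-dimethyloct-2-enoic acid | CCCC[C@@H](C)/C=C(\C)C(=O)O
F9 | step 12 | (2E,4R)-2,4-dimethyloct-2-enoyl chloride | CCCC[C@@H](C)/C=C(\C)C(Cl)=O
F10 | step 13 | (1R,2RS,5R,6R)-5-(hydroxymethyl)-3-iodo-5-(triethylsilyloxy)-7-oxabicyclo[4.1.0]hept-3-en-2-ol (carbinol epimers) | IC1=C[C@@](O[Si](CC)(CC)CC)(CO)[C@@H]2O[C@@H]2C1O
F11 | step 13 | (1S,5R,6R)-5-(hydroxymethyl)-3-iodo-5-(triethylsilyloxy)-7-oxabicyclo[4.1.0]hept-3-en-2-one | IC1=C[C@@](O[Si](CC)(CC)CC)(CO)[C@@H]2O[C@@H]2C1=O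
F12 | step 13 | (2E,4R)-N-[(1S,5R,6R)-5-(hydroxymethyl)-2-oxo-5-(triethylsilyloxy)-7-oxabicyclo[4.1.0]hept-3-en-3-yl]-2,4-dimethyloct-2-enamide | CCCC[C@@H](C)/C=C(\C)C(=O)NC1=C[C@@](O[Si](CC)(CC)CC)(CO)[C@@H]2O[C@@H]2C1=O
F13 | step 21 | ethyl (2E,4E,6E)-7-[(1R,2S,6S)-4-{[(2E,4R)-2,4-dimethyloct-2-enoyl]amino}-5-oxo-2-(triethylsilyloxy)-7-oxabicyclo[4.1.0]hept-3-en-2-yl]hepta-2,4,6-trienoate | CCCC[C@@H](C)/C=C(\C)C(=O)NC1=C[C@@](O[Si](CC)(CC)CC)(/C=C/C=C/C=C/C(=O)OCC)[C@@H]2O[C@@H]2C1=O
F14 | step 21 | (2E,4E,6E)-7-[(1R,2S,6S)-4-{[(2E,4R)-2,4-dimethyloct-2-enoyl]amino}-5-oxo-2-(triethylsilyloxy)-7-oxabicyclo[4.1.0]hept-3-en-2-yl]hepta-2,4,6-trienoic acid | CCCC[C@@H](C)/C=C(\C)C(=O)NC1=C[C@@](O[Si](CC)(CC)CC)(/C=C/C=C/C=C/C(=O)O)[C@@H]2O[C@@H]2C1=O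
A1 | alternative 1 | syn 3,4:5,6-bis-epoxide of 1-(tert-butyldimethylsilyloxy)-4-[(triisopropylsilyl)ethynyl]cyclohexane, both oxiranes anti to the silyloxy group | C1[C@@H]3O[C@]3(C#C[Si](C(C)C)(C(C)C)C(C)C)[C@@H]2O[C@@H]2[C@H]1O[Si](C)(C)C(C)(C)C
A2 | alternative 1 | tert-butyldimethyl{[(1S)-4-[(triisopropylsilyl)ethynyl]cyclohexa-2,4-dien-1-yl]oxy}silane | C1C=C(C#C[Si](C(C)C)(C(C)C)C(C)C)C=C[C@H]1O[Si](C)(C)C(C)(C)C
A3 | alternative 2 | (1S,2S)-3-bromocyclohexa-3,5-diene-1,2-diol | O[C@H]1C=CC=C(Br)[C@H]1O
A4 | alternative 2 | bromobenzene | Brc1ccccc1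
A5 | alternative 3 | syn-5,6-epoxy-4-hydroxy-4-[(triisopropylsilyl)ethynyl]cyclohex-2-en-1-one with the ring configuration of the target | C1=C[C@@](O)(C#C[Si](C(C)C)(C(C)C)C(C)C)[C@@H]2O[C@@H]2C1=O
A6 | alternative 3 | 4-hydroxy-4-[(triisopropylsilyl)ethynyl]cyclohexa-2,5-dien-1-one | O=C1C=CC(O)(C#C[Si](C(C)C)(C(C)C)C(C)C)C=C1
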